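The route rests on cutting ring A at C2–C3 and C4–C5 (labdane numbering): C3 and C4 with the geminal methyls are one molecule of isobutylene lodged between the C2 carbinol and the C5 ring-fusion carbon. In one operation a silylium catalyst with a confined chiral anion lets isobutylene add to the C2 aldehyde of an acyclic (2E,6Z,10E)-trienal; the C4 cation closes ring A on the C5=C10 alkene, ring B follows, and an allylsilane ends the cascade as the C8 exocyclic methylene. C2, set by the catalyst, relays to C5, C9 and C10 through a chair–chair transition state. The precursor already carries the whole side chain, built by two acetoacetate-dianion/enol-triflate cycles.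

Key step: step 13

Remark: the sense of induction of the chiral acid in step 13 is assumed; the catalyst antipode that gives (2R) would be fixed by a screen, and the (S,S)-catalyst is written for definiteness.

Step 1
Reactants: 1 tert-butyl(but-3-yn-1-yloxy)dimethylsilane
Product: 3 (E)-5-((tert-butyldimethylsilyl)oxy)-3-methylpent-2-en-1-ol, via (E)-alkenyldimethylalane 2 (not isolated)
Conditions: Me3Al, Cp2ZrCl2 (0.25 equiv), CH2Cl2, 0 °C to rt; then n-BuLi, THF, −78 °C; (CH2O)n, −78 °C to rt
Reagents that add atoms: trimethylaluminium, C[Al](C)C; paraformaldehyde (as formaldehyde), C=O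
Why: Negishi carboalumination adds methyl and aluminium syn across the terminal alkyne with methyl on the internal carbon, and the alanate is hydroxymethylated with retention, which fixes the (E)-alkene that becomes C5=C10.

Step 2
Reactants: 3 (E)-5-((tert-butyldimethylsilyl)oxy)-3-methylpent-2-en-1-ol
Product: 4 (E)-((5-bromo-3-methylpent-3-en-1-yl)oxy)(tert-butyl)dimethylsilane
Conditions: CBr4, PPh3, CH2Cl2, 0 °C
Reagents that add atoms: carbon tetrabromide, BrC(Br)(Br)Br
Why: The Appel reaction converts the primary allylic alcohol into the bromide by SN2 at CH2, without change of alkene geometry or loss of the silyl ether.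

Step 3
Reactants: 4 (E)-((5-bromo-3-methylpent-3-en-1-yl)oxy)(tert-butyl)dimethylsilane, 5 methyl acetoacetate
Product: 7 methyl (E)-9-((tert-butyldimethylsilyl)oxy)-7-methyl-3-oxonon-6-enoate, via methyl acetoacetate dianion 6 (not isolated)
Conditions: 5, NaH, THF, 0 °C; n-BuLi, 0 °C; then 4, 0 °C
Reagents that add atoms: none
Why: In this acetoacetate dianion alkylation the more basic terminal carbanion displaces the allylic bromide (SN2), which forms C6–C7 and leaves the β-keto ester for the next step.

Step 4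
Reactants: 7 methyl (E)-9-((tert-butyldimethylsilyl)oxy)-7-methyl-3-oxonon-6-enoate
Product: 8 methyl (2Z,6E)-9-((tert-butyldimethylsilyl)oxy)-7-methyl-3-(((trifluoromethyl)sulfonyl)oxy)nona-2,6-dienoate
Conditions: Tf2O, sat. aq. LiOH, hexanes, 5 °C
Reagents that add atoms: trifluoromethanesulfonic anhydride, O=S(=O)(OS(=O)(=O)C(F)(F)F)C(F)(F)F
Why: Enol triflate formation from the lithium-chelated (Z)-enolate places the triflate cis to the ester, which sets the C8=C9 geometry.

Step 5
Reactants: 8 methyl (2Z,6E)-9-((tert-butyldimethylsilyl)oxy)-7-methyl-3-(((trifluoromethyl)sulfonyl)oxy)nona-2,6-dienoate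
Product: 9 methyl (2Z,6E)-9-((tert-butyldimethylsilyl)oxy)-7-methyl-3-((trimethylsilyl)methyl)nona-2,6-dienoate
Conditions: Me3SiCH2MgCl, Pd(PPh3)4 (5 mol%), THF, 0 °C to rt
Reagents that add atoms: (trimethylsilyl)methylmagnesium chloride, C[Si](C)(C)C[Mg]Cl
Why: Kumada–Corriu coupling of the enol triflate with a Grignard reagent that has no β-hydrogen proceeds with retention, which builds the allylsilane terminator with CH2SiMe3 cis to the ester.

Step 6
Reactants: 9 methyl (2Z,6E)-9-((tert-butyldimethylsilyl)oxy)-7-methyl-3-((trimethylsilyl)methyl)nona-2,6-dienoate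
Product: 10 (2Z,6E)-9-((tert-butyldimethylsilyl)oxy)-7-methyl-3-((trimethylsilyl)methyl)nona-2,6-dien-1-ol
Conditions: i-Bu2AlH, CH2Cl2, −78 °C; aq. potassium sodium tartrate
Reagents that add atoms: none
Why: 1,2-Reduction of the enoate by the aluminium hydride gives the allylic alcohol and leaves the allylsilane and the silyl ether untouched.

Step 7
Reactants: 10 (2Z,6E)-9-((tert-butyldimethylsilyl)oxy)-7-methyl-3-((trimethylsilyl)methyl)nona-2,6-dien-1-ol
Product: 12 tert-butyl(((3E,7Z)-9-chloro-3-methyl-7-((trimethylsilyl)methyl)nona-3,7-dien-1-yl)oxy)dimethylsilane, via allylic mesylate 11 (not isolated)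
Conditions: MsCl, 2,4,6-collidine, LiCl, DMF, 0 °C
Reagents that add atoms: lithium chloride, [Li+].[Cl-]
Why: Mesylation and chloride displacement (SN2) under buffered, non-acidic conditions give the primary allylic chloride without protodesilylation or allylic transposition.

Step 8
Reactants: 12 tert-butyl(((3E,7Z)-9-chloro-3-methyl-7-((trimethylsilyl)methyl)nona-3,7-dien-1-yl)oxy)dimethylsilane, 13 tert-butyl acetoacetate
Product: 15 tert-butyl (6Z,10E)-13-((tert-butyldimethylsilyl)oxy)-11-methyl-3-oxo-7-((trimethylsilyl)methyl)trideca-6,10-dienoate, via tert-butyl acetoacetate dianion 14 (not isolated)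
Conditions: 13, NaH, THF, 0 °C; n-BuLi, 0 °C; then 12, 0 °C
Reagents that add atoms: none
Why: A second acetoacetate dianion alkylation (SN2 at the primary allylic chloride) forms C11–C12 and delivers the β-keto ester of the side chain.

Step 9
Reactants: 15 tert-butyl (6Z,10E)-13-((tert-butyldimethylsilyl)oxy)-11-methyl-3-oxo-7-((trimethylsilyl)methyl)trideca-6,10-dienoate
Product: 16 tert-butyl (2E,6Z,10E)-13-((tert-butyldimethylsilyl)oxy)-11-methyl-3-(((trifluoromethyl)sulfonyl)oxy)-7-((trimethylsilyl)methyl)trideca-2,6,10-trienoate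
Conditions: Tf2O, aq. Me4NOH, hexanes, 5 °C
Reagents that add atoms: trifluoromethanesulfonic anhydride, O=S(=O)(OS(=O)(=O)C(F)(F)F)C(F)(F)F
Why: Enol triflate formation with the non-chelating tetramethylammonium counter-ion goes through the (E)-enolate, so the triflate ends trans to the ester and the chain cis to it, as C13=C14 requires.

Step 10
Reactants: 16 tert-butyl (2E,6Z,10E)-13-((tert-butyldimethylsilyl)oxy)-11-methyl-3-(((trifluoromethyl)sulfonyl)oxy)-7-((trimethylsilyl)methyl)trideca-2,6,10-trienoate
Product: 17 tert-butyl (2E,6Z,10E)-3-(acetoxymethyl)-13-((tert-butyldimethylsilyl)oxy)-11-methyl-7-((trimethylsilyl)methyl)trideca-2,6,10-trienoate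
Conditions: AcOCH2ZnBr (from AcOCH2Br, Zn, LiCl, THF), Pd(PPh3)4 (5 mol%), THF, rt
Reagents that add atoms: (acetoxymethyl)zinc bromide, CC(=O)OC[Zn]Br, made in the flask from bromomethyl acetate, CC(=O)OCBr
Why: Negishi coupling of the enol triflate with an acyloxymethylzinc reagent (a hydroxymethyl anion equivalent) proceeds with retention and gives the (E)-enoate with CH2OAc trans to the ester.

Step 11
Reactants: 17 tert-butyl (2E,6Z,10E)-3-(acetoxymethyl)-13-((tert-butyldimethylsilyl)oxy)-11-methyl-7-((trimethylsilyl)methyl)trideca-2,6,10-trienoate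
Product: 18 tert-butyl (2E,6Z,10E)-3-(acetoxymethyl)-13-hydroxy-11-methyl-7-((trimethylsilyl)methyl)trideca-2,6,10-trienoate
Conditions: HF·pyridine, pyridine, THF, 0 °C to rt
Reagents that add atoms: none
Why: Buffered fluoride desilylation removes the primary silyl ether, while the tert-butyl ester, the acetate and the allylsilane are stable to these conditions.

Step 12
Reactants: 18 tert-butyl (2E,6Z,10E)-3-(acetoxymethyl)-13-hydroxy-11-methyl-7-((trimethylsilyl)methyl)trideca-2,6,10-trienoate
Product: 19 tert-butyl (2E,6Z,10E)-3-(acetoxymethyl)-11-methyl-13-oxo-7-((trimethylsilyl)methyl)trideca-2,6,10-trienoate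
Conditions: Dess–Martin periodinane, NaHCO3, CH2Cl2, 0 °C; used crude at once
Reagents that add atoms: none
Why: Dess–Martin oxidation under bicarbonate buffering should give the β,γ-unsaturated aldehyde without migration of the C5=C10 alkene into conjugation.

Step 13
Reactants: 19 tert-butyl (2E,6Z,10E)-3-(acetoxymethyl)-11-methyl-13-oxo-7-((trimethylsilyl)methyl)trideca-2,6,10-trienoate, 20 isobutylene (2-methylpropene)
Product: 22 tert-butyl (2E)-3-(acetoxymethyl)-5-[(1R,4aR,7R,8aR)-7-hydroxy-5,5,8a-trimethyl-2-methylidenedecahydronaphthalen-1-yl]pent-2-enoate, via O-trimethylsilyl ether 21 (not isolated)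
Conditions: (S,S)-IDPi (confined imidodiphosphorimidate Brønsted acid, 3 mol%), methallyltrimethylsilane (5 mol%, silylium initiator), isobutylene/CH2Cl2 (1:4), −78 °C, slow addition of 19; then aq. citric acid, THF, 0 °C
Reagents that add atoms: none
Why: Proposed new method: the catalyst, silylated in situ, pairs Me3Si+ with a confined chiral imidodiphosphorimidate anion and turns the C2 aldehyde into a silyloxocarbenium ion that isobutylene attacks through its CH2 terminus (Prins addition, C2–C3); the tertiary C4 cation, which has no basic neighbour for the ene pathway, is captured by C5 of the (E)-C5=C10 alkene (C4–C5), the C10 cation by C9 of the allylsilane, and loss of Me3Si+ gives the C8=C17 methylene and returns silylium to the anion. The closest known reaction types are the imidodiphosphorimidate/silylium-catalysed Hosomi–Sakurai and hetero-Diels–Alder reactions of aliphatic aldehydes with allylsilanes and simple dienes, the Me2AlCl-promoted Prins/ene addition of isobutylene to aldehydes, and allylsilane-terminated cation–olefin bicyclisations. Ring A closes 6-endo-trig at the C5=C10 alkene and ring B 6-endo-trig at the C8=C9 allylsilane, both through chair transition states. C2 (R) is set by the chiral anion in the Prins addition; C5 and C10 follow from anti addition across the (E)-alkene with the C2–OSiMe3 group equatorial (trans ring fusion, 5-H anti to the C10 methyl), and C9 from the (Z)-allylsilane geometry, which places C11 equatorial. The step needs isobutylene, not the allylsilane of a second substrate molecule, to capture the oxocarbenium ion, which isobutylene as co-solvent and the slow addition of 19 secure, and it needs cyclisation to outrun proton loss, which the non-basic anion and the O-silyl group secure.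

Step 14
Reactants: 22 tert-butyl (2E)-3-(acetoxymethyl)-5-[(1R,4aR,7R,8aR)-7-hydroxy-5,5,8a-trimethyl-2-methylidenedecahydronaphthalen-1-yl]pent-2-enoate
Product: 24 (2E)-3-(acetoxymethyl)-5-[(1R,4aR,7R,8aR)-7-hydroxy-5,5,8a-trimethyl-2-methylidenedecahydronaphthalen-1-yl]pent-2-enoic acid, via bis(trimethylsilyl) derivative 23 (not isolated)
Conditions: TMSOTf, 2,6-lutidine, CH2Cl2, 0 °C; then pH 4 aq. buffer
Reagents that add atoms: none
Why: Silyl triflate-mediated tert-butyl ester cleavage (alkyl–oxygen fission with loss of isobutylene) under lutidine buffering spares the acetate and the exocyclic alkene, and aqueous work-up cleaves the silyl ester and silyl ether.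

Compound list
1 | tert-butyl(but-3-yn-1-yloxy)dimethylsilane | C#CCCO[Si](C)(C)C(C)(C)C | starting material
2 | (E)-alkenyldimethylalane from 1 (Al cis to methyl) | C[Al](C)/C=C(\C)CCO[Si](C)(C)C(C)(C)C | intermediate
3 | (E)-5-((tert-butyldimethylsilyl)oxy)-3-methylpent-2-en-1-ol | OC/C=C(\C)CCO[Si](C)(C)C(C)(C)C | intermediate
4 | (E)-((5-bromo-3-methylpent-3-en-1-yl)oxy)(tert-butyl)dimethylsilane | BrC/C=C(\C)CCO[Si](C)(C)C(C)(C)C | intermediate
5 | methyl acetoacetate | COC(=O)CC(C)=O | starting material
6 | methyl acetoacetate dianion (sodium lithium salt) | [Na+].[Li+].[CH2-]C(=O)[CH-]C(=O)OC | intermediate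
7 | methyl (E)-9-((tert-butyldimethylsilyl)oxy)-7-methyl-3-oxonon-6-enoate | COC(=O)CC(=O)CC/C=C(\C)CCO[Si](C)(C)C(C)(C)C | intermediate
8 | methyl (2Z,6E)-9-((tert-butyldimethylsilyl)oxy)-7-methyl-3-(((trifluoromethyl)sulfonyl)oxy)nona-2,6-dienoate | COC(=O)/C=C(\OS(=O)(=O)C(F)(F)F)CC/C=C(\C)CCO[Si](C)(C)C(C)(C)C | intermediate
9 | methyl (2Z,6E)-9-((tert-butyldimethylsilyl)oxy)-7-methyl-3-((trimethylsilyl)methyl)nona-2,6-dienoate | COC(=O)/C=C(\C[Si](C)(C)C)CC/C=C(\C)CCO[Si](C)(C)C(C)(C)C | intermediate
10 | (2Z,6E)-9-((tert-butyldimethylsilyl)oxy)-7-methyl-3-((trimethylsilyl)methyl)nona-2,6-dien-1-ol | OC/C=C(\C[Si](C)(C)C)CC/C=C(\C)CCO[Si](C)(C)C(C)(C)C | intermediate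
11 | methanesulfonate of 10 | CS(=O)(=O)OC/C=C(\C[Si](C)(C)C)CC/C=C(\C)CCO[Si](C)(C)C(C)(C)C | intermediate
12 | tert-butyl(((3E,7Z)-9-chloro-3-methyl-7-((trimethylsilyl)methyl)nona-3,7-dien-1-yl)oxy)dimethylsilane | ClC/C=C(\C[Si](C)(C)C)CC/C=C(\C)CCO[Si](C)(C)C(C)(C)C | intermediate
13 | tert-butyl acetoacetate | CC(=O)CC(=O)OC(C)(C)C | starting material
14 | tert-butyl acetoacetate dianion (sodium lithium salt) | [Na+].[Li+].[CH2-]C(=O)[CH-]C(=O)OC(C)(C)C | intermediate
15 | tert-butyl (6Z,10E)-13-((tert-butyldimethylsilyl)oxy)-11-methyl-3-oxo-7-((trimethylsilyl)methyl)trideca-6,10-dienoate | CC(C)(C)OC(=O)CC(=O)CC/C=C(\C[Si](C)(C)C)CC/C=C(\C)CCO[Si](C)(C)C(C)(C)C | intermediate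
16 | tert-butyl (2E,6Z,10E)-13-((tert-butyldimethylsilyl)oxy)-11-methyl-3-(((trifluoromethyl)sulfonyl)oxy)-7-((trimethylsilyl)methyl)trideca-2,6,10-trienoate | CC(C)(C)OC(=O)/C=C(/OS(=O)(=O)C(F)(F)F)CC/C=C(\C[Si](C)(C)C)CC/C=C(\C)CCO[Si](C)(C)C(C)(C)C | intermediate
17 | tert-butyl (2E,6Z,10E)-3-(acetoxymethyl)-13-((tert-butyldimethylsilyl)oxy)-11-methyl-7-((trimethylsilyl)methyl)trideca-2,6,10-trienoate | CC(C)(C)OC(=O)/C=C(/COC(C)=O)CC/C=C(\C[Si](C)(C)C)CC/C=C(\C)CCO[Si](C)(C)C(C)(C)C | intermediate
18 | tert-butyl (2E,6Z,10E)-3-(acetoxymethyl)-13-hydroxy-11-methyl-7-((trimethylsilyl)methyl)trideca-2,6,10-trienoate | CC(C)(C)OC(=O)/C=C(/COC(C)=O)CC/C=C(\C[Si](C)(C)C)CC/C=C(\C)CCO | intermediate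
19 | tert-butyl (2E,6Z,10E)-3-(acetoxymethyl)-11-methyl-13-oxo-7-((trimethylsilyl)methyl)trideca-2,6,10-trienoate | CC(C)(C)OC(=O)/C=C(/COC(C)=O)CC/C=C(\C[Si](C)(C)C)CC/C=C(\C)CC=O | intermediate
20 | isobutylene (2-methylpropene) | CC(C)=C | starting material
21 | O-trimethylsilyl ether of 22 (C2–OSiMe3, equatorial) | C=C1CC[C@@H]2C(C)(C)C[C@@H](O[Si](C)(C)C)C[C@@]2(C)[C@@H]1CC/C(=C\C(=O)OC(C)(C)C)COC(C)=O | intermediate
22 | tert-butyl (2E)-3-(acetoxymethyl)-5-[(1R,4aR,7R,8aR)-7-hydroxy-5,5,8a-trimethyl-2-methylidenedecahydronaphthalen-1-yl]pent-2-enoate | C=C1CC[C@@H]2C(C)(C)C[C@@H](O)C[C@@]2(C)[C@@H]1CC/C(=C\C(=O)OC(C)(C)C)COC(C)=O | intermediate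
23 | trimethylsilyl ester and C2 trimethylsilyl ether of 24 | C=C1CC[C@@H]2C(C)(C)C[C@@H](O[Si](C)(C)C)C[C@@]2(C)[C@@H]1CC/C(=C\C(=O)O[Si](C)(C)C)COC(C)=O | intermediate
24 | (2E)-3-(acetoxymethyl)-5-[(1R,4aR,7R,8aR)-7-hydroxy-5,5,8a-trimethyl-2-methylidenedecahydronaphthalen-1-yl]pent-2-enoic acid; in labdane numbering (2R,5R,9R,10R)-16-acetoxy-2-hydroxylabda-8(17),13E-dien-15-oic acid | C=C1CC[C@@H]2C(C)(C)C[C@@H](O)C[C@@]2(C)[C@@H]1CC/C(=C\C(=O)O)COC(C)=O | target

Total step count: 14. Longest linear sequence: 14 steps (from 1).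

Steps most likely to fail

Step 13. The silyloxocarbenium ion may be captured by the allylsilane of a second substrate molecule (oligomerisation), the C4 cation may lose a proton before ring A closes, or the Prins addition may discriminate the aldehyde faces poorly. The fallback uses known reactions and sets out from aldehyde 19. Reagent-controlled allylboration with B-methallyldiisopinocampheylborane (antipode chosen for the R alcohol; Et2O, −78 °C, ethanolamine work-up) forms C2–C3 and gives tert-butyl (2E,6Z,10E,13R)-3-(acetoxymethyl)-13-hydroxy-11,15-dimethyl-7-((trimethylsilyl)methyl)hexadeca-2,6,10,15-tetraenoate F1. A hydrogen-atom-transfer-initiated radical–polar crossover bicyclisation then follows, with N,N'-bis(3,5-di-tert-butylsalicylidene)-1,2-cyclohexanediaminocobalt (a divalent cobalt salen complex), N-fluoro-2,4,6-trimethylpyridinium tetrafluoroborate and PhSiH3 in hexafluoroisopropanol. It generates the C4 radical/cation selectively at the 1,1-disubstituted alkene, closes rings A and B under control of the C2 stereocentre with allylsilane termination, and comes back to the route at 22.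

Step 7. The γ-silyl allylic chloride may undergo desilylative 1,4-elimination or allylic transposition during its formation and during the alkylation of step 8. The fallback introduces silicon only after the C11–C12 bond exists and sets out from enol triflate 8. Reduction with i-Bu2AlH gives (2Z,6E)-9-((tert-butyldimethylsilyl)oxy)-1-hydroxy-7-methylnona-2,6-dien-3-yl trifluoromethanesulfonate F2. MsCl, collidine and LiCl give (2Z,6E)-9-((tert-butyldimethylsilyl)oxy)-1-chloro-7-methylnona-2,6-dien-3-yl trifluoromethanesulfonate F3. Alkylation of the dianion of 13 gives tert-butyl (6Z,10E)-13-((tert-butyldimethylsilyl)oxy)-11-methyl-3-oxo-7-(((trifluoromethyl)sulfonyl)oxy)trideca-6,10-dienoate F4. Kumada–Corriu coupling with excess Me3SiCH2MgCl and Pd(PPh3)4, in which the first equivalent masks the β-keto ester as its magnesium enolate, comes back to the route at 15.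

Step 10. Zerovalent palladium may ionise the newly formed allylic acetate, and transmetalation of the α-acyloxy zinc reagent may be slow. The fallback sets out from enol triflate 16. Stille coupling with (tributylstannyl)methanol (Pd(PPh3)4, LiCl, dioxane, 90 °C) gives tert-butyl (2E,6Z,10E)-13-((tert-butyldimethylsilyl)oxy)-3-(hydroxymethyl)-11-methyl-7-((trimethylsilyl)methyl)trideca-2,6,10-trienoate F5, an allylic alcohol that palladium does not ionise. Separate acetylation (Ac2O, pyridine, DMAP) comes back to the route at 17.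

Further compounds
F1 | step 13 | tert-butyl (2E,6Z,10E,13R)-3-(acetoxymethyl)-13-hydroxy-11,15-dimethyl-7-((trimethylsilyl)methyl)hexadeca-2,6,10,15-tetraenoate | CC(C)(C)OC(=O)/C=C(/COC(C)=O)CC/C=C(\C[Si](C)(C)C)CC/C=C(\C)C[C@H](O)CC(C)=C
F2 | step 7 | (2Z,6E)-9-((tert-butyldimethylsilyl)oxy)-1-hydroxy-7-methylnona-2,6-dien-3-yl trifluoromethanesulfonate | OC/C=C(\OS(=O)(=O)C(F)(F)F)CC/C=C(\C)CCO[Si](C)(C)C(C)(C)C
F3 | step 7 | (2Z,6E)-9-((tert-butyldimethylsilyl)oxy)-1-chloro-7-methylnona-2,6-dien-3-yl trifluoromethanesulfonate | ClC/C=C(\OS(=O)(=O)C(F)(F)F)CC/C=C(\C)CCO[Si](C)(C)C(C)(C)C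
F4 | step 7 | tert-butyl (6Z,10E)-13-((tert-butyldimethylsilyl)oxy)-11-methyl-3-oxo-7-(((trifluoromethyl)sulfonyl)oxy)trideca-6,10-dienoate | CC(C)(C)OC(=O)CC(=O)CC/C=C(\OS(=O)(=O)C(F)(F)F)CC/C=C(\C)CCO[Si](C)(C)C(C)(C)C
F5 | step 10 | tert-butyl (2E,6Z,10E)-13-((tert-butyldimethylsilyl)oxy)-3-(hydroxymethyl)-11-methyl-7-((trimethylsilyl)methyl)trideca-2,6,10-trienoate | CC(C)(C)OC(=O)/C=C(/CO)CC/C=C(\C[Si](C)(C)C)CC/C=C(\C)CCO[Si](C)(C)C(C)(C)C
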